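Late in the larch run L still climbs, from 27.1 % at 15.0 min to 45.9 % at 40.0 min, but per minute it gains less than it did just before, so we first ask which charge holds L back in each flask.

common to all: Q 49 mM

| run | J | E | temperature | remark | time |
|---|---|---|---|---|---|
| larch | 1.2 equiv | 1.4 equiv | 32 °C | run made earlier |  |
| cedar | 1.2 equiv | 2 equiv | 49 °C | run made earlier |  |
| maple | 0.96 equiv | 1.2 equiv | 32 °C | run made earlier |  |
| teal | 0.800 equiv | 1.20 equiv | 55 °C |  | 40 min |
| violet | 0.300 equiv | 1.20 equiv | 25 °C |  | 40 min |
| red | 1.20 equiv | 1.20 equiv | 25 °C |  | 40 min |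
| green | 2.40 equiv | 1.80 equiv | 25 °C |  | 40 min |
| grey | 4.80 equiv | 1.20 equiv | 55 °C |  | 40 min |

| run | time / min | L / % |
|---|---|---|
| larch | 3.00 | 7.9 |
| larch | 8.00 | 16.7 |
| larch | 15.0 | 27.1 |
| larch | 40.0 | 45.9 |
| cedar | 1.50 | 13.3 |
| cedar | 5.00 | 32.2 |
| cedar | 8.00 | 40.9 |
| cedar | 12.0 | 49.2 |
| maple | 3.00 | 6.1 |
| maple | 8.00 | 13.3 |
| maple | 15.0 | 23.0 |
| maple | 40.0 | 38.0 |

(each reading ± 0.5 percentage points)

* the flasks put in order of amount of L, in percent of the Q charged, best first, at 40 min (teal / violet / red / green / grey)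
* the amount of L, in percent of the Q charged of the flask you put first, at 40 min
* the amount of L, in percent of the Q charged of the flask you put last, at 40 min

Follow one molecule of Q. Its step to L gives one G. No Z is charged, so that Z came from E, which gave up a second G. If J takes up each G as X, each L costs two J. So we define the ceiling C, the smallest of half the J charge, the E charge and the Q charge, in equivalents of Q, which names the limiting reagent: for teal, 40.0 %. For grey C is 100 %, and for violet 15.0 %.

The readings fit this. Larch stands at 45.9 % and maple at 38.0 % at 40.0 min, against ceilings of 60.0 % and 48.0 %.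

Next comes the rate. We take the rate of L as k times the Q left times Z, with Z the J charge less two L while J limits. Integrating this through larch at 8.00 min gives k = 0.0224 min⁻¹. Cedar at 5.00 min gives 0.0952 min⁻¹. Running ln k straight in temperature gives 0.159 min⁻¹ at 55 °C and 0.0124 min⁻¹ at 25 °C.

In grey J is in excess, so Z is the E charge less L, and the law gives 93.9 %. Violet, under its ceiling, gives 9.12 %. We commit to those two.

The weak link is teal, since C assumes that G leaves through J, and G → D is a second door. The same law gives larch 43.4 % at 40.0 min, and the reading stands 2.5 percentage points above it, with a scatter of 0.5 points. So teal's C is a soft stop that L may pass, and we leave teal's place open.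

The forecast reads grey > green > teal > red > violet, with grey at 92 % (83 % to 97 %), lower than ours, violet at 10 % (8 % to 13 %), and “Teal: plateau 40%, plus leak, about 49%”. The flasks give grey > teal > green > red > violet.

    Q + Z → G + L (k = 0.00490 L mol⁻¹ s⁻¹, Ea = 63.0 kJ mol⁻¹)
    G + J ⇌ X, settled at all times (K = 1.40 × 10⁵ L mol⁻¹, ΔH = 2.00 kJ mol⁻¹)
    Z + G ⇌ E, settled at all times (K = 4500 L mol⁻¹, ΔH = −8.00 kJ mol⁻¹)
    G → D (k = 9.20 × 10⁻⁴ s⁻¹, Ea = 94.0 kJ mol⁻¹)
    (constants at 25 °C)

Grey gives 92.9 % and violet 11.4 %, while teal gives 74.6 %, which is 35 points above its C, with 43.5 mM of D. In grey, the half-life of Q by Q + Z is 6.5 min at 4.64 min and 18 min at 40.0 min. That is shorter than the run, and 7.1 % of the Q remains under a C of 100 %. Grey charged with 0.300 equiv of E has C = 30.0 % and stands at 29.7 %.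

The runs are calculated from invented constants.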